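The earlier runs and the new flask are calculated for substances that don't exist; the scatter is artificial.

Take the easy step first and work with what is left, not what is made: divide [right-handed substrate] by [left-handed substrate] and take the natural logarithm, and you have one dimensionless number, N, the depth of the resolution.

| flask | left-handed substrate | right-handed substrate | partner | precatalyst | remark | time |
|---|---|---|---|---|---|---|
| Friday's | 10 mM | 10 mM | 20 mM | 29 µM | run made earlier |  |
| Wednesday's | 10 mM | 10 mM | 20 mM | 110 µM | run made earlier |  |
| alder | 10 mM | 10 mM | 20.0 mM | 50 µM |  | 5.0 h |
| maple | 10 mM | 10 mM | 20.0 mM | 150 µM |  | 5.0 h |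
- Friday's (time / h: right-handed substrate / %, left-handed substrate / %): 1.00: 49.2, 47.9; 2.00: 50.1, 41.9; 3.00: 50.3, 36.0; 4.00: 49.2, 28.2; 5.00: 49.5, 23.5
- Wednesday's (time / h: right-handed substrate / %, left-handed substrate / %): 1.00: 51.1, 41.6; 2.00: 50.4, 26.8; 3.00: 48.6, 17.2; 4.00: 48.8, 10.1; 5.00: 48.4, 6.0

(standard deviation of a reading: 0.5 percentage points)
- catalyst is single-handed; left-handed substrate and right-handed substrate are mirror images of each other, charged as a racemate, each of them at the stated concentration
- an excess is the difference of the two amounts in percent of their sum
- an excess is below zero if the other one leads
- the winner by excess of right-handed substrate over left-handed substrate among what is left of the two; "neither" if no more than 2 percentage points parts them (alder / maple / neither)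
- excess of right-handed substrate over left-handed substrate among what is left of the two at the end, alder
- excess of right-handed substrate over left-handed substrate among what is left of the two at the end, maple

1. You read the excess off N, because with the ratio x = e^N, the excess is x less one over x plus one.

2. At 5.00 h, Friday's run has N = 0.745 and Wednesday's has N = 2.09, while [right-handed substrate] ends at 49.5 % and 48.4 %, so N follows the loss of left-handed substrate.

3. Wednesday's run holds 3.79 times the precatalyst of Friday's run and reaches 2.81 times its N, so with the charges of substrates and partner and the time held as they are in these runs, I take N as a power of the precatalyst charge, with exponent 0.773.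

4. Scaling from Friday's N, my reckoning gives alder N = 1.14, an excess of 51.4 %, and maple N = 2.65, an excess of 86.8 %, which puts maple ahead.

5. To test whether one number is enough, read the exponent again at 3.00 h: it comes to 0.850, and used on Friday's N this moves alder to 53.1 % and maple to 90.6 %, so maple stays ahead, and the two exponents, both read off scattered readings, part by 0.0770.

The forecast, which works from rate constants where I use end ratios, says maple, with alder at 51 % and maple at 86 %: “That is a 2.8-fold rise for a 3.8-fold loading”.

The flask gives maple, with alder at 53.7 % and maple at 87.6 %.

    partner + catalyst + left-handed substrate → catalyst + left-handed product (k = 370 /M²/s)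
    partner + catalyst + right-handed substrate → catalyst + right-handed product (k = 3.60 /M²/s)
    partner + precatalyst → catalyst + spent reagent (k = 0.00240 /M/s)
    left-handed product ⇌ right-handed product (k = 2.00 × 10⁻⁶ /s)
    partner ⇌ dormant form (K = 0.170, k = 7.80 × 10⁻⁵ /s)

Those excesses mean N = 1.20 for alder and 2.72 for maple, against my 1.14 and 2.65. For the neighbour of alder with 12.0 µM of precatalyst, the same scaling gives N = 0.377, an excess of 18.6 %, and that flask gives 18.0 %. The rate constant of the step to left-handed product is 103 times that of the step to right-handed product, the selectivity factor. At the end of alder, 99 % of the charged right-handed substrate stands against 30 % of the charged left-handed substrate.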